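**Retrosynthetic overview**
1. Target 15 ← (6S)-O,S-ketal 14: phenylsulfanyl at C4 is exchanged for methoxy through the aryloxy-stabilised C4 oxocarbenium ion, and the C6 allyl group steers methanol (sets 4R).
2. 14 ← quaternary β-keto allyl ester 13 by enantioselective decarboxylative protonation at C6 (sets 6S); 13 ← annulation product 10 by C6 allylation, then γ-sulfenylation at C4.
3. Ring A (the only ring made) ← Michael–Dieckmann annulation forming C4–C5 and C1–C6 from butenoate 6 (C1–C4) and allyl acrylate 7 (C5, C6).
4. 6 ← phenol 4 (O-allylation and Claisen rearrangement of 3,4-dimethoxyphenol) and chloro enol ether 5.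
5. Feature used: in ring A the vinylogous ester C1(=O)–C2=C3(OMe) carries the oxygenated C4 on its γ-side, and C4 is linked to the carbonyl-adjacent C6 by the single methylene C5, so C1–C4 map onto a 4-aryloxy-3-methoxybut-2-enoate and C5–C6 onto an acrylate.

Key step: step 4

**Remarks on the chemistry (assumptions)**
- Ring A locants in the Why lines are those of the target: C1 carbonyl, C2=C3(OMe), C4 ketal carbon, C5 methylene, C6 allyl-bearing carbon. Formal names of intermediates use their own locants.
- In the target (4R,6S) the C6 allyl group is cis to the C4 aryloxy group and trans to the C4 methoxy group.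
- The palladium/PHOX protonation is written for the t-Bu-PHOX enantiomer that gives (6S).
- Compound 5 is a catalogue compound and is used as purchased.

**Route**

Step 1
Reactants: 1 3,4-dimethoxyphenol; 2 allyl bromide
Product: 3 4-(allyloxy)-1,2-dimethoxybenzene
Conditions: K2CO3, acetone, reflux
Reagents that add atoms: none
Why: Williamson ether synthesis, in which the phenoxide displaces bromide from the allylic halide by SN2 and O-alkylation dominates under carbonate/acetone conditions.

Step 2
Reactants: 3 4-(allyloxy)-1,2-dimethoxybenzene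
Product: 4 2-allyl-4,5-dimethoxyphenol
Conditions: N,N-diethylaniline, 195 °C, argon
Reagents that add atoms: none
Why: The aromatic Claisen rearrangement ([3,3]-sigmatropic shift followed by tautomerisation) should deliver the allyl group mainly to the unhindered ortho carbon para to the 3-methoxy group rather than to the ortho carbon flanked by that methoxy group, and chromatography removes the minor regioisomer.

Step 3
Reactants: 4 2-allyl-4,5-dimethoxyphenol; 5 methyl (2E)-4-chloro-3-methoxybut-2-enoate
Product: 6 methyl (2E)-4-(2-allyl-4,5-dimethoxyphenoxy)-3-methoxybut-2-enoate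
Conditions: K2CO3, KI (10 mol %), DMF, 50 °C
Reagents that add atoms: none
Why: Williamson-type SN2 displacement of the activated allylic chloride by the phenoxide, under a carbonate base too weak to touch the γ-protons or the enol ether, so the (2E) geometry that holds the ester cis to C4 is kept for the later ring closure.

Step 4
Reactants: 6 methyl (2E)-4-(2-allyl-4,5-dimethoxyphenoxy)-3-methoxybut-2-enoate; 7 allyl acrylate
Product: 10 allyl 5-(2-allyl-4,5-dimethoxyphenoxy)-4-methoxy-2-oxocyclohex-3-ene-1-carboxylate (racemic diastereomer mixture), via lithium dienolate 8 (not isolated), via open-chain lithium ester enolate 9 (not isolated)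
Conditions: LiN(i-Pr)2 (1.1 equiv), THF, −78 °C; add 7, −78 to −20 °C; AcOH, −78 °C
Reagents that add atoms: none
Why: LiN(i-Pr)2 removes a C4 proton of 6 to give the U-shaped lithium dienolate 8, whose γ-carbon C4 adds to the β-carbon of 7 (C4–C5 bond), and the ester enolate 9 so formed attacks the methyl ester carbonyl C1, which the (2E) enol ether holds on the same side as C4, and expels methoxide (C1–C6 bond). The closest known reaction type is the Michael–Dieckmann (Michael–Claisen) annulation of γ-deprotonated 3-alkoxybut-2-enoates and of o-toluate anions with acrylates and enones. Ring A closes in the favoured 6-(enolexo)-exo-trig mode. C4 and C6 arise without control, so 10 is expected as a racemic and partly enolised mixture, which costs nothing because C6 later passes through a planar enolate and C4 through a planar oxocarbenium ion. The step needs γ- instead of α-attack of the dienolate and 1,4- instead of 1,2-addition to the acrylate: the delocalised anion is soft and the acrylate β-carbon unhindered, only the γ-adduct keeps the push–pull enoate and can cyclise, and the ring closure is pulled forward because the released methoxide turns 10 into its stable β-keto ester enolate. Quenching cold with acetic acid returns neutral 10 before aryloxide loss or ester exchange can start.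

Step 5
Reactants: 10 allyl 5-(2-allyl-4,5-dimethoxyphenoxy)-4-methoxy-2-oxocyclohex-3-ene-1-carboxylate; 2 allyl bromide
Product: 11 allyl 1-allyl-5-(2-allyl-4,5-dimethoxyphenoxy)-4-methoxy-2-oxocyclohex-3-ene-1-carboxylate (racemic diastereomer mixture)
Conditions: K2CO3, acetone, 50 °C
Reagents that add atoms: none
Why: C-alkylation of the β-keto ester enolate with a soft allylic bromide (acetoacetic-ester-type alkylation) makes C6 quaternary without any need for control, which brings in the future C6 allyl group and removes the α′-proton so that only C4 can be enolised in the next step.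

Step 6
Reactants: 11 allyl 1-allyl-5-(2-allyl-4,5-dimethoxyphenoxy)-4-methoxy-2-oxocyclohex-3-ene-1-carboxylate
Product: 13 allyl 1-allyl-5-(2-allyl-4,5-dimethoxyphenoxy)-4-methoxy-2-oxo-5-(phenylsulfanyl)cyclohex-3-ene-1-carboxylate (racemic diastereomer mixture), via trimethylsilyl dienol ether 12 (not isolated)
Conditions: Me3SiCl, LiN(i-Pr)2, THF, −78 °C; evaporate, pentane, filter; PhSCl (1.0 equiv), CH2Cl2, −78 °C
Reagents that add atoms: benzenesulfenyl chloride, ClSc1ccccc1; chlorotrimethylsilane, C[Si](C)(C)Cl (its silyl group stays only in intermediate 12)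
Why: With C6 blocked the base can only remove the C4 proton, silylation gives the 1-silyloxy-3-methoxy diene 12, and the sulfenyl chloride should attack its terminal carbon C4 (γ-sulfenylation of an O-silylated dienolate) because that path gives the cation stabilised by both the C3 methoxy and the C1 silyloxy groups and because this electron-rich diene should react far faster than the isolated alkenes or the arene at −78 °C, the new C4 centre being formed without control.

Step 7
Reactants: 13 allyl 1-allyl-5-(2-allyl-4,5-dimethoxyphenoxy)-4-methoxy-2-oxo-5-(phenylsulfanyl)cyclohex-3-ene-1-carboxylate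
Product: 14 (6S)-6-allyl-4-(2-allyl-4,5-dimethoxyphenoxy)-3-methoxy-4-(phenylsulfanyl)cyclohex-2-en-1-one (both C4 epimers)
Conditions: Pd2(dba)3 (5 mol %), t-Bu-PHOX (12.5 mol %, using the enantiomer that gives the 6S ketone), Meldrum's acid (2.5 equiv), 1,4-dioxane, 23 °C
Reagents that add atoms: none
Why: In this palladium-catalysed enantioselective decarboxylative protonation, zerovalent palladium ionises the allyl ester, CO2 is lost, and the PHOX-bound palladium enolate is protonated at C6 by Meldrum's acid (whose anion takes up the allyl fragment), so the C6 configuration is set by the ligand on a planar enolate and all stereoisomers of 13 should converge on the (6S) series.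

Step 8
Reactants: 14 (6S)-6-allyl-4-(2-allyl-4,5-dimethoxyphenoxy)-3-methoxy-4-(phenylsulfanyl)cyclohex-2-en-1-one
Product: 15 (4R,6S)-6-allyl-4-(2-allyl-4,5-dimethoxyphenoxy)-3,4-dimethoxycyclohex-2-en-1-one (target)
Conditions: MeOTf (2 equiv), 2,6-di-tert-butyl-4-methylpyridine (3 equiv), MeOH/CH2Cl2 (1:4), 4 Å molecular sieves, −40 to 0 °C
Reagents that add atoms: methanol, CO
Why: Methyl triflate S-methylates the phenylsulfanyl group (thioglycoside-type activation), methyl phenyl sulfide leaves from either C4 epimer to give the same aryloxy-stabilised oxocarbenium ion, and methanol should add along the pseudoaxial trajectory of the half-chair that keeps the C6 allyl group pseudoequatorial, which places the new methoxy group trans to the allyl group and so sets (4R) under control of the (6S) centre, while the hindered pyridine keeps the medium non-acidic so that neither C6 nor the mixed ketal equilibrates.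

**Compound list**
1 | 3,4-dimethoxyphenol | COc1ccc(O)cc1OC | starting material
2 | allyl bromide | C=CCBr | starting material
3 | 4-(allyloxy)-1,2-dimethoxybenzene | C=CCOc1ccc(OC)c(OC)c1 | intermediate
4 | 2-allyl-4,5-dimethoxyphenol | C=CCc1cc(OC)c(OC)cc1O | intermediate
5 | methyl (2E)-4-chloro-3-methoxybut-2-enoate | COC(=O)/C=C(/OC)CCl | starting material
6 | methyl (2E)-4-(2-allyl-4,5-dimethoxyphenoxy)-3-methoxybut-2-enoate | C=CCc1cc(OC)c(OC)cc1OC/C(OC)=C\C(=O)OC | intermediate
7 | allyl acrylate | C=CC(=O)OCC=C | starting material
8 | lithium dienolate of 6: lithium 4-(2-allyl-4,5-dimethoxyphenoxy)-1,3-dimethoxybuta-1,3-dien-1-olate (enolate geometry not defined) | [Li+].[O-]C(OC)=CC(OC)=COc1cc(OC)c(OC)cc1CC=C | intermediate (not isolated)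
9 | lithium C6 enolate of 7-allyl 1-methyl (2E)-4-(2-allyl-4,5-dimethoxyphenoxy)-3-methoxyhept-2-enedioate (racemic) | [Li+].C=CCOC([O-])=CCC(Oc1cc(OC)c(OC)cc1CC=C)/C(OC)=C\C(=O)OC | intermediate (not isolated)
10 | allyl 5-(2-allyl-4,5-dimethoxyphenoxy)-4-methoxy-2-oxocyclohex-3-ene-1-carboxylate (racemic, both centres undefined) | C=CCOC(=O)C1CC(Oc2cc(OC)c(OC)cc2CC=C)C(OC)=CC1=O | intermediate
11 | allyl 1-allyl-5-(2-allyl-4,5-dimethoxyphenoxy)-4-methoxy-2-oxocyclohex-3-ene-1-carboxylate (racemic, both centres undefined) | C=CCOC(=O)C1(CC=C)CC(Oc2cc(OC)c(OC)cc2CC=C)C(OC)=CC1=O | intermediate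
12 | allyl 1-allyl-5-(2-allyl-4,5-dimethoxyphenoxy)-4-methoxy-2-(trimethylsilyloxy)cyclohexa-2,4-diene-1-carboxylate (racemic) | C=CCOC(=O)C1(CC=C)CC(Oc2cc(OC)c(OC)cc2CC=C)=C(OC)C=C1O[Si](C)(C)C | intermediate (not isolated)
13 | allyl 1-allyl-5-(2-allyl-4,5-dimethoxyphenoxy)-4-methoxy-2-oxo-5-(phenylsulfanyl)cyclohex-3-ene-1-carboxylate (racemic, both centres undefined) | C=CCOC(=O)C1(CC=C)CC(Oc2cc(OC)c(OC)cc2CC=C)(Sc2ccccc2)C(OC)=CC1=O | intermediate
14 | (6S)-6-allyl-4-(2-allyl-4,5-dimethoxyphenoxy)-3-methoxy-4-(phenylsulfanyl)cyclohex-2-en-1-one (C4 undefined, both epimers) | C=CC[C@H]1CC(Oc2cc(OC)c(OC)cc2CC=C)(Sc2ccccc2)C(OC)=CC1=O | intermediate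
15 | (4R,6S)-6-allyl-4-(2-allyl-4,5-dimethoxyphenoxy)-3,4-dimethoxycyclohex-2-en-1-one | C=CCc1cc(OC)c(OC)cc1O[C@]1(OC)C[C@H](CC=C)C(=O)C=C1OC | target

**Totals**
Total step count: 8. Longest linear sequence: 8 steps (1 to 15); 2, 5 and 7 are purchased.

**Three steps most likely to fail**

Risk 1 (step 4). The dienolate may add through its α-carbon, the acrylate may oligomerise anionically, or the ester enolate may close too slowly onto the deactivated push–pull methyl ester. Fallback, from 6 back to 10: the dienolate is O-silylated (LiN(i-Pr)2, Me3SiCl, THF, −78 °C) to give the ketene silyl acetal {[4-(2-allyl-4,5-dimethoxyphenoxy)-1,3-dimethoxybuta-1,3-dien-1-yl]oxy}trimethylsilane F1. This 1,1,3-trioxygenated diene is heated with 7 (toluene, 80 °C) in a Diels–Alder reaction, in which its nucleophilic terminus C4 bonds to the acrylate β-carbon, to give the cycloadduct allyl 5-(2-allyl-4,5-dimethoxyphenoxy)-2,4-dimethoxy-2-(trimethylsilyloxy)cyclohex-3-ene-1-carboxylate F2. Dilute HCl in THF at 0 °C then cleaves the silyl methyl ketal and returns to the route at 10. The same two bonds are made, but by a neutral cycloaddition instead of an anionic cascade.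

Risk 2 (step 7). The resident C4 centre of the racemic substrate may oppose the ligand in one diastereomeric enolate (mismatched pairing), which would erode the enantiomeric purity at C6; allyl transfer may also compete with proton transfer. Fallback, from 13 back to 15: the ester is removed without asymmetric induction (Pd(PPh3)4, HCO2H, Et3N, THF) to give the stereorandom ketone 6-allyl-4-(2-allyl-4,5-dimethoxyphenoxy)-3-methoxy-4-(phenylsulfanyl)cyclohex-2-en-1-one F3. The conditions of step 8 convert it into the racemic trans ketal, 15 together with its (4S,6R) enantiomer, F4. Preparative chromatography on a chiral stationary phase (amylose tris(3,5-dimethylphenylcarbamate), supercritical CO2/MeOH) resolves it and returns to the route at 15.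

Risk 3 (step 8). Methylation may occur at the vinylogous ester oxygen instead of at sulfur, the oxocarbenium ion may lose a C5 proton and aromatise, or methanol may add with poor facial selectivity. Fallback, from 14 back to 15: the sulfide is oxidised chemoselectively ((NH4)6Mo7O24·4H2O cat., H2O2, EtOH, 0 °C) to the sulfone (6S)-6-allyl-4-(2-allyl-4,5-dimethoxyphenoxy)-3-methoxy-4-(phenylsulfonyl)cyclohex-2-en-1-one F5. Its sulfinate group is then displaced by methanol under mild Lewis acid assistance (MgBr2·OEt2, NaHCO3, MeOH/THF, 0 °C), which avoids any alkylating agent and returns to the route at 15 through the same oxocarbenium ion.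

**Further compounds**
F1 | step 4 | {[4-(2-allyl-4,5-dimethoxyphenoxy)-1,3-dimethoxybuta-1,3-dien-1-yl]oxy}trimethylsilane (double-bond geometry not defined) | C=CCc1cc(OC)c(OC)cc1OC=C(OC)C=C(OC)O[Si](C)(C)C
F2 | step 4 | allyl 5-(2-allyl-4,5-dimethoxyphenoxy)-2,4-dimethoxy-2-(trimethylsilyloxy)cyclohex-3-ene-1-carboxylate (racemic, centres undefined) | C=CCOC(=O)C1CC(Oc2cc(OC)c(OC)cc2CC=C)C(OC)=CC1(OC)O[Si](C)(C)C
F3 | step 7 | 6-allyl-4-(2-allyl-4,5-dimethoxyphenoxy)-3-methoxy-4-(phenylsulfanyl)cyclohex-2-en-1-one (all stereoisomers) | C=CCC1CC(Oc2cc(OC)c(OC)cc2CC=C)(Sc2ccccc2)C(OC)=CC1=O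
F4 | step 7 | racemic trans ketal: 15 together with its (4S,6R) enantiomer | C=CCc1cc(OC)c(OC)cc1O[C@]1(OC)C[C@H](CC=C)C(=O)C=C1OC.C=CCc1cc(OC)c(OC)cc1O[C@@]1(OC)C[C@@H](CC=C)C(=O)C=C1OC
F5 | step 8 | (6S)-6-allyl-4-(2-allyl-4,5-dimethoxyphenoxy)-3-methoxy-4-(phenylsulfonyl)cyclohex-2-en-1-one (both C4 epimers) | C=CC[C@H]1CC(Oc2cc(OC)c(OC)cc2CC=C)(S(=O)(=O)c2ccccc2)C(OC)=CC1=O
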